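Time was what this meeting argued over: how the share of isomer of the product in isomer plus target moves from 6.0 min to 25 h in the closed, isothermal flask, which Thursday's run has followed up to 5.00 h.

- Thursday's: substrate 0.046 M; partner 1.2 equiv; free catalyst 5 mol%; the very flask that is asked about, followed so far
- flask: substrate 0.046 M; partner 1.20 equiv; free catalyst 5 mol%; time 25 h

Thursday's run (percent of the substrate charged)

| time / h | isomer of the product / % | target / % | substrate / % |
|---|---|---|---|
| 0.417 | 1.9 | 4.1 | 93.5 |
| 1.33 | 5.6 | 13.8 | 82.1 |
| 2.50 | 9.6 | 20.8 | 70.9 |
| 4.00 | 12.5 | 26.6 | 61.4 |
| 5.00 | 14.9 | 29.5 | 55.5 |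

(readings scatter by 0.5 percentage points)

* share of isomer of the product in isomer of the product plus target at 6.0 min
* share of isomer of the product in isomer of the product plus target at 1.5 h
* share of isomer of the product in isomer of the product plus target at 25 h



The secretary argued that if substrate and partner give target (amount P, rate constant k_P) and isomer of the product (amount Q, rate constant k_Q) side by side, the same product of concentrations stands in both rates and cancels from dQ/dP = k_Q/k_P, so that the integral keeps Q/P constant so long as no other step acts. From the readings up to 2.50 h, summed, she read 30.6% for what she named the kinetic share φ, the fraction of new product that leaves as isomer under kinetic control, φ = k_Q/(k_P + k_Q). She committed to φ at 6.0 min and 1.5 h, and to φ as a lower mark at 25 h, noting that Thursday's reading at 5.00 h already gives 33.6%, above φ. The forecaster, who held that “the isomer forms mainly in parallel with the target, not after it”, went further and put a figure on the last time: 30%, 31% and 42%.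

The simulation of this flask gives 28.0%, 29.6% and 47.4%, so the forecast's first two figures hold within the tolerance and its last lies 5.4 percentage points too low.

    substrate + partner ⇌ target (K = 33.0 L mol⁻¹, k = 6.50 × 10⁻⁴ L mol⁻¹ s⁻¹)
    substrate + partner ⇌ isomer of the product (K = 54.0 L mol⁻¹, k = 2.50 × 10⁻⁴ L mol⁻¹ s⁻¹)
    target + free catalyst ⇌ isomer of the product + free catalyst, rate k3*[free catalyst]*[target] forward; the back reaction follows from the equilibrium constant (k = 0.00580 L mol⁻¹ s⁻¹)
    2 free catalyst → spent catalyst (k = 0.00520 L mol⁻¹ s⁻¹)
    2 free catalyst ⇌ resting dimer (K = 10000 L mol⁻¹, k = 0.0840 L mol⁻¹ s⁻¹)

The step that φ measures, substrate and partner going to isomer of the product, is the main reason for the share of this flask at 25 h: the simulated run of this flask without that step, both ways, ends at 12.2% in place of 47.4%. The 17 points by which this flask ends above φ come in part from the falling back of target to substrate and partner, for the simulated run of this flask without that back step ends at 28.2%. In the neighbour charged with 0.078 M of substrate, concentration cancels from φ, so φ again gives 30.6% for the early share, and the computed neighbour flask gives 28.0% at 6.0 min and 49.1% at 25 h.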